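**Retrosynthetic overview**

- The strategy rests on the aryl ester link O1–C8a of the six-membered lactone ring and on the only stereocentre, C4, which sits next to ring-fusion carbon C4a. Excising O1 (Baeyer–Villiger retron) joins C2 to C8a and leaves an (R)-3-aryl-indan-1-one.
- The C3–C3a bond of that indanone is traced to a bare arene C–H of a racemic 1,3-diarylprop-2-yn-1-ol (stereoconvergent rhodium cascade). The alcohol is cut at the carbinol–alkyne bond into an aryl aldehyde and an aryl acetylene.
- The bibenzyl CH2–aryl bond of the aldehyde comes from a B-alkyl Suzuki coupling of hydroborated 3,4-dimethoxystyrene.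
- Ring order: the cyclopentanone ring is closed first (step 6), oxygen insertion then enlarges it to the dihydrocoumarin lactone (step 7), and the three phenols are freed last.

Key step: step 6

Assumption: which BINAP enantiomer leads to the (R)-ketone is settled by a small trial run with assignment of configuration; the descriptor (R) denotes the same spatial arrangement in 14, 15 and 16, because the ranking ring-fusion carbon > catechol aryl > CH2 > H holds in all three.

**Route**

Step 1
Reactants: 1 4-bromo-3-hydroxybenzaldehyde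
Product: 2 3-(benzyloxy)-4-bromobenzaldehyde
Conditions: BnBr (1.1 equiv), K2CO3 (1.5 equiv), DMF, rt
Reagents that add atoms: benzyl bromide, BrCc1ccccc1
Why: Williamson etherification of the phenoxide, with aldehyde and aryl bromide inert to carbonate and benzyl bromide.

Step 2
Reactants: 2 3-(benzyloxy)-4-bromobenzaldehyde
Product: 3 2-(benzyloxy)-1-bromo-4-(dimethoxymethyl)benzene
Conditions: HC(OMe)3 (3 equiv), TsOH·H2O (2 mol%), MeOH, rt; Et3N quench
Reagents that add atoms: trimethyl orthoformate, COC(OC)OC; methanol, CO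
Why: Acid-catalysed acetalization driven by the orthoformate as water scavenger masks the aldehyde, which the B-alkyl borane of the next step could otherwise reduce by β-hydride transfer.

Step 3
Reactants: 4 3,4-dimethoxystyrene; 3 2-(benzyloxy)-1-bromo-4-(dimethoxymethyl)benzene
Product: 7 3-(benzyloxy)-4-[2-(3,4-dimethoxyphenyl)ethyl]benzaldehyde, via B-alkyl-9-BBN borane 5 (not isolated), via coupled dimethyl acetal 6 (not isolated)
Conditions: 4 (1.3 equiv), 9-BBN (1.25 equiv), THF, 0 °C to rt; then 3 (1.0 equiv), PdCl2(dppf)·CH2Cl2 (3 mol%), 3 M aq NaOH (3 equiv), THF, 65 °C; then 2 M aq HCl, THF, rt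
Reagents that add atoms: 9-borabicyclo[3.3.1]nonane (9-BBN), B1C2CCCC1CCC2 (stays in 5 only); water, O (aldehyde oxygen of 7)
Why: 9-BBN hydroborates the styrene at the terminal carbon, the B-alkyl borane enters a hydroxide-promoted B-alkyl Suzuki–Miyaura coupling with the aryl bromide, and aqueous acid then hydrolyses the dimethyl acetal while the benzyl and methyl ethers stay untouched.

Step 4
Reactants: 8 3,4-bis(benzyloxy)benzaldehyde
Product: 9 1,2-bis(benzyloxy)-4-ethynylbenzene
Conditions: dimethyl (1-diazo-2-oxopropyl)phosphonate (1.3 equiv), K2CO3 (2 equiv), MeOH/THF, rt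
Reagents that add atoms: Ohira–Bestmann reagent (dimethyl (1-diazo-2-oxopropyl)phosphonate), CC(=O)C(=[N+]=[N-])P(=O)(OC)OC
Why: Ohira–Bestmann variant of the Seyferth–Gilbert homologation, in which the diazomethylphosphonate anion released by methanolysis olefinates the non-enolizable aldehyde and the vinylidene formed on loss of nitrogen rearranges to the terminal alkyne.

Step 5
Reactants: 9 1,2-bis(benzyloxy)-4-ethynylbenzene; 7 3-(benzyloxy)-4-[2-(3,4-dimethoxyphenyl)ethyl]benzaldehyde
Product: 12 rac-1-{3-(benzyloxy)-4-[2-(3,4-dimethoxyphenyl)ethyl]phenyl}-3-[3,4-bis(benzyloxy)phenyl]prop-2-yn-1-ol, via lithium acetylide 10 (not isolated), via lithium alkoxide 11 (not isolated)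
Conditions: 9 (1.2 equiv), n-BuLi (1.15 equiv), THF, −78 °C; then 7 (1.0 equiv), −78 to 0 °C; sat. aq NH4Cl
Reagents that add atoms: n-butyllithium, [Li]CCCC (lithium in 10 and 11 only)
Why: 1,2-Addition of a lithium acetylide to an aryl aldehyde, left racemic on purpose because the carbinol centre is erased in the next step.

Step 6
Reactants: 12 rac-1-{3-(benzyloxy)-4-[2-(3,4-dimethoxyphenyl)ethyl]phenyl}-3-[3,4-bis(benzyloxy)phenyl]prop-2-yn-1-ol
Product: 14 (R)-6-(benzyloxy)-3-[3,4-bis(benzyloxy)phenyl]-5-[2-(3,4-dimethoxyphenyl)ethyl]-2,3-dihydro-1H-inden-1-one, via ynone 13 (not isolated)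
Conditions: [RhCl(C2H4)2]2 (2.5 mol%), one enantiomer of BINAP (6 mol%, the antipode giving (R)-14), KOH (10 mol%), degassed THF, 60 °C, argon
Reagents that add atoms: none
Why: KOH converts the chloride precatalyst into a monovalent rhodium alkoxide of 12, which loses β-hydride to give the achiral ynone 13 and Rh–H; syn hydrorhodation of the triple bond places rhodium α to the carbonyl, a 1,4-rhodium shift moves the metal to an ortho C–H of the aroyl ring, the aryl–rhodium adds to the enone β-carbon, and the oxa-π-allyl rhodium is protonated by the next molecule of 12. The closest known reaction type is the rhodium/chiral bisphosphine isomerization of racemic α-arylpropargyl alcohols to β-chiral 1-indanones, applied here to an aryl-capped alkyne and a more highly substituted carbinol arene. The five-membered ketone ring closes by intramolecular 1,4-carbometalation, a formal 5-endo-trig closure, forming the bond between the former alkyne carbon (later lactone C4) and the arene carbon para to the benzyloxy group (later C4a). The single stereocentre arises in this carbometalation under catalyst control: the biaryl bisphosphine decides which enone face the aryl–rhodium attacks, and since the carbinol centre has vanished in 13, both enantiomers of 12 funnel into one product. Site selectivity between the two ortho C–H bonds is required and is secured sterically, as the C–H wedged between carbonyl and benzyloxy group is shielded and rhodium settles para to the ether; the alkyne aryl group ends up trans to rhodium after syn addition and is out of reach for the shift.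

Step 7
Reactants: 14 (R)-6-(benzyloxy)-3-[3,4-bis(benzyloxy)phenyl]-5-[2-(3,4-dimethoxyphenyl)ethyl]-2,3-dihydro-1H-inden-1-one
Product: 15 (R)-7-(benzyloxy)-4-[3,4-bis(benzyloxy)phenyl]-6-[2-(3,4-dimethoxyphenyl)ethyl]-3,4-dihydro-2H-chromen-2-one
Conditions: mCPBA (2.0 equiv), TsOH·H2O (1.0 equiv), CH2Cl2, 0 °C to rt, dark; aq Na2S2O3/NaHCO3 work-up
Reagents that add atoms: mCPBA (3-chloroperoxybenzoic acid), OOC(=O)c1cccc(Cl)c1
Why: Baeyer–Villiger oxidation in which the aryl carbon C7a, para to the alkyl chain, migrates from the Criegee adduct in preference to CH2 and becomes lactone C8a, the known conversion of 3-aryl-1-indanones into 4-aryl-3,4-dihydrocoumarins, which leaves the remote stereocentre untouched.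

Step 8
Reactants: 15 (R)-7-(benzyloxy)-4-[3,4-bis(benzyloxy)phenyl]-6-[2-(3,4-dimethoxyphenyl)ethyl]-3,4-dihydro-2H-chromen-2-one
Product: 16 (R)-4-(3,4-dihydroxyphenyl)-6-[2-(3,4-dimethoxyphenyl)ethyl]-7-hydroxy-3,4-dihydro-2H-chromen-2-one (target CNP0376539.1)
Conditions: H2 (1 atm), Pd/C (10 wt% palladium on carbon), EtOAc/THF, rt
Reagents that add atoms: none
Why: Hydrogenolysis of the three aryl benzyl ethers in a non-alcoholic solvent, so that the aryl lactone is not opened, with C4 (not α to the carbonyl) configurationally safe.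

**Compound list**

1 | 4-bromo-3-hydroxybenzaldehyde | O=Cc1ccc(Br)c(O)c1 | starting material
2 | 3-(benzyloxy)-4-bromobenzaldehyde | O=Cc1ccc(Br)c(OCc2ccccc2)c1 | intermediate
3 | 2-(benzyloxy)-1-bromo-4-(dimethoxymethyl)benzene | COC(OC)c1ccc(Br)c(OCc2ccccc2)c1 | intermediate
4 | 3,4-dimethoxystyrene | C=Cc1ccc(OC)c(OC)c1 | starting material
5 | 9-[2-(3,4-dimethoxyphenyl)ethyl]-9-borabicyclo[3.3.1]nonane | COc1ccc(CCB2C3CCCC2CCC3)cc1OC | intermediate
6 | 2-(benzyloxy)-4-(dimethoxymethyl)-1-[2-(3,4-dimethoxyphenyl)ethyl]benzene | COc1ccc(CCc2ccc(C(OC)OC)cc2OCc2ccccc2)cc1OC | intermediate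
7 | 3-(benzyloxy)-4-[2-(3,4-dimethoxyphenyl)ethyl]benzaldehyde | COc1ccc(CCc2ccc(C=O)cc2OCc2ccccc2)cc1OC | intermediate
8 | 3,4-bis(benzyloxy)benzaldehyde | O=Cc1ccc(OCc2ccccc2)c(OCc2ccccc2)c1 | starting material
9 | 1,2-bis(benzyloxy)-4-ethynylbenzene | C#Cc1ccc(OCc2ccccc2)c(OCc2ccccc2)c1 | intermediate
10 | lithium [3,4-bis(benzyloxy)phenyl]acetylide | [Li]C#Cc1ccc(OCc2ccccc2)c(OCc2ccccc2)c1 | intermediate
11 | lithium alkoxide of racemic alcohol 12 | COc1ccc(CCc2ccc(C(O[Li])C#Cc3ccc(OCc4ccccc4)c(OCc4ccccc4)c3)cc2OCc2ccccc2)cc1OC | intermediate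
12 | rac-1-{3-(benzyloxy)-4-[2-(3,4-dimethoxyphenyl)ethyl]phenyl}-3-[3,4-bis(benzyloxy)phenyl]prop-2-yn-1-ol | COc1ccc(CCc2ccc(C(O)C#Cc3ccc(OCc4ccccc4)c(OCc4ccccc4)c3)cc2OCc2ccccc2)cc1OC | intermediate
13 | 1-{3-(benzyloxy)-4-[2-(3,4-dimethoxyphenyl)ethyl]phenyl}-3-[3,4-bis(benzyloxy)phenyl]prop-2-yn-1-one (achiral, formed on rhodium) | COc1ccc(CCc2ccc(C(=O)C#Cc3ccc(OCc4ccccc4)c(OCc4ccccc4)c3)cc2OCc2ccccc2)cc1OC | intermediate
14 | (R)-6-(benzyloxy)-3-[3,4-bis(benzyloxy)phenyl]-5-[2-(3,4-dimethoxyphenyl)ethyl]-2,3-dihydro-1H-inden-1-one | COc1ccc(CCc2cc3c(cc2OCc2ccccc2)C(=O)C[C@@H]3c2ccc(OCc4ccccc4)c(OCc4ccccc4)c2)cc1OC | intermediate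
15 | (R)-7-(benzyloxy)-4-[3,4-bis(benzyloxy)phenyl]-6-[2-(3,4-dimethoxyphenyl)ethyl]-3,4-dihydro-2H-chromen-2-one | COc1ccc(CCc2cc3c(cc2OCc2ccccc2)OC(=O)C[C@@H]3c2ccc(OCc4ccccc4)c(OCc4ccccc4)c2)cc1OC | intermediate
16 | (R)-4-(3,4-dihydroxyphenyl)-6-[2-(3,4-dimethoxyphenyl)ethyl]-7-hydroxy-3,4-dihydro-2H-chromen-2-one | COc1ccc(CCc2cc3c(cc2O)OC(=O)C[C@@H]3c2ccc(O)c(O)c2)cc1OC | target

**Step count and risks**

Total step count: 8. Longest linear sequence: 7 steps (1 → 2 → 3 → 7 → 12 → 14 → 15 → 16).

Steps most likely to fail: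

1. Step 6. The alkenyl–rhodium may be protonated before the 1,4-shift, so that the cascade stalls at simple redox isomerization. Facial selectivity with an aryl-substituted enone may be poor, or metalation may go to the hindered ortho C–H. The aryl-capped alkyne and the trisubstituted carbinol arene are believed to lie outside the best-documented scope. The fallback puts the lactone oxygen in place before the stereocentre and sets the stereocentre by an intermolecular conjugate arylation. It sets out from borane 5 (made from 4 as in step 3) and comes back to the route at 15. 6-Bromo-7-hydroxy-2H-chromen-2-one F1 (catalogue compound) would be benzylated (BnBr, K2CO3, DMF) to 7-(benzyloxy)-6-bromo-2H-chromen-2-one F2. B-alkyl Suzuki coupling of F2 with 5 (PdCl2(dppf), K3PO4, DMF/THF, 60 °C) should give 7-(benzyloxy)-6-[2-(3,4-dimethoxyphenyl)ethyl]-2H-chromen-2-one F3. Rhodium-catalysed asymmetric 1,4-addition (Hayashi–Miyaura reaction) of 3,4-bis(benzyloxy)phenylboronic acid F4 (catalogue compound) to F3 (Rh(acac)(C2H4)2, the SEGPHOS antipode giving (R), dioxane/H2O, 60 °C) should then deliver 15 directly, bypassing steps 5 to 7.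

2. Step 7. Oxygen insertion into the aryl ketone may be slow, and the peracid may attack the benzyloxy-substituted rings before insertion is complete; some CH2 migration is also possible. The fallback changes the phenol protection so that the oxidation runs on acyloxy-deactivated rings. It sets out from 14 and comes back at 16. Debenzylation of 14 (BCl3, pentamethylbenzene, CH2Cl2, −78 °C, which spares the methyl ethers and the ketone) would give (R)-3-(3,4-dihydroxyphenyl)-5-[2-(3,4-dimethoxyphenyl)ethyl]-6-hydroxy-2,3-dihydro-1H-inden-1-one F5. Acetylation (Ac2O, pyridine) would give the triacetate of that indanone F6. Baeyer–Villiger oxidation under more forcing conditions (mCPBA, TFA, CH2Cl2, rt) should give (R)-7-acetoxy-4-(3,4-diacetoxyphenyl)-6-[2-(3,4-dimethoxyphenyl)ethyl]-3,4-dihydro-2H-chromen-2-one F7. HCl in MeOH would remove the acetates and open the lactone to methyl (R)-3-(3,4-dihydroxyphenyl)-3-{2,4-dihydroxy-5-[2-(3,4-dimethoxyphenyl)ethyl]phenyl}propanoate F8. TsOH in toluene at 80 °C under argon should close the ring again to 16.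

3. Step 3. The B-alkyl coupling may suffer from protodeboronation of the borane, β-hydride elimination at alkyl–palladium, or slow oxidative addition next to the ortho benzyloxy group. The fallback builds the two-carbon bridge as an alkene first. It sets out from 3 and 4 and comes back at 6, which is hydrolysed to 7 as in step 3. Heck coupling of 3 with 4 (Pd(OAc)2, P(o-tol)3, Et3N, DMF, 100 °C) would give (E)-2-(benzyloxy)-4-(dimethoxymethyl)-1-[2-(3,4-dimethoxyphenyl)ethenyl]benzene F9. Diimide reduction of the stilbene double bond (TsNHNH2, NaOAc, THF/H2O, reflux), which leaves benzyl ether and acetal alone, should give 6.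

**Further compounds**

F1 | step 6 | 6-bromo-7-hydroxy-2H-chromen-2-one | O=C1C=Cc2cc(Br)c(O)cc2O1
F2 | step 6 | 7-(benzyloxy)-6-bromo-2H-chromen-2-one | O=C1C=Cc2cc(Br)c(OCc3ccccc3)cc2O1
F3 | step 6 | 7-(benzyloxy)-6-[2-(3,4-dimethoxyphenyl)ethyl]-2H-chromen-2-one | COc1ccc(CCc2cc3C=CC(=O)Oc3cc2OCc2ccccc2)cc1OC
F4 | step 6 | 3,4-bis(benzyloxy)phenylboronic acid | OB(O)c1ccc(OCc2ccccc2)c(OCc2ccccc2)c1
F5 | step 7 | (R)-3-(3,4-dihydroxyphenyl)-5-[2-(3,4-dimethoxyphenyl)ethyl]-6-hydroxy-2,3-dihydro-1H-inden-1-one | COc1ccc(CCc2cc3c(cc2O)C(=O)C[C@@H]3c2ccc(O)c(O)c2)cc1OC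
F6 | step 7 | (R)-6-acetoxy-3-(3,4-diacetoxyphenyl)-5-[2-(3,4-dimethoxyphenyl)ethyl]-2,3-dihydro-1H-inden-1-one | COc1ccc(CCc2cc3c(cc2OC(C)=O)C(=O)C[C@@H]3c2ccc(OC(C)=O)c(OC(C)=O)c2)cc1OC
F7 | step 7 | (R)-7-acetoxy-4-(3,4-diacetoxyphenyl)-6-[2-(3,4-dimethoxyphenyl)ethyl]-3,4-dihydro-2H-chromen-2-one | COc1ccc(CCc2cc3c(cc2OC(C)=O)OC(=O)C[C@@H]3c2ccc(OC(C)=O)c(OC(C)=O)c2)cc1OC
F8 | step 7 | methyl (R)-3-(3,4-dihydroxyphenyl)-3-{2,4-dihydroxy-5-[2-(3,4-dimethoxyphenyl)ethyl]phenyl}propanoate | COC(=O)C[C@@H](c1cc(CCc2ccc(OC)c(OC)c2)c(O)cc1O)c1ccc(O)c(O)c1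
F9 | step 3 | (E)-2-(benzyloxy)-4-(dimethoxymethyl)-1-[2-(3,4-dimethoxyphenyl)ethenyl]benzene | COc1ccc(/C=C/c2ccc(C(OC)OC)cc2OCc2ccccc2)cc1OC
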